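**Route overview**

- Cuts (carotenoid numbering: ring C1–C6, chain C7–C15 and C15'–C7'): first the O–Si bond at C3 and the oxygen on C8', reading the acetyl group C8'(=O)–C7'H3 as a terminal alkyne C8'≡C7'–H; then the C6–C7 bond between ring and alkyne; then the C11=C12 and C11'=C12' double bonds.
- Enabling feature: with the acetyl group written as C≡C–H, the chain C7–C7' (seven E double bonds, methyls on C9, C13, C13', C9') is a twofold-symmetric diyne with two identical HC≡C–C(CH3)=CH ends. The cyclohexene ring on C6 is the only element that breaks the symmetry, and C6 can be armed in one way only, as the C5=C6 enol triflate of a ketone whose other alpha carbon (C1) is quaternary.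
- Forward: the six-membered ring is bought as 4-oxoisophorone and never opened (two enzymatic reductions, silylation, triflation). The chain grows in both directions from a C10 dialdehyde by a double Wittig reaction with a C6 enynyl phosphonium salt. Ring and chain are joined at C6–C7 by one mono-Sonogashira coupling of the symmetric diyne, then the remaining alkyne is hydrated to the methyl ketone and the silyl ether removed.
- Stereochemistry: C3 (R) is set by the ketoreductase step. 9E and 9'E come with the bought E-enynol; 13E, 15E and 13'E come with the bought dialdehyde; 11E and 11'E come from the Wittig step after thermal relaxation of the hindered cis isomers.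

Key step: step 8

Remark on the chemistry: carotenoid numbering is used for ring and chain positions throughout, and both reductases are assumed to be available as recombinant preparations with glucose/glucose dehydrogenase cofactor recycling.

**Route**

Step 1
Reactants: 1 4-oxoisophorone (2,6,6-trimethylcyclohex-2-ene-1,4-dione)
Product: 2 (6R)-levodione [(6R)-2,2,6-trimethylcyclohexane-1,4-dione]
Conditions: ene-reductase OYE2 (Old Yellow Enzyme family), NADP+ (cat.), glucose dehydrogenase, D-glucose, KH2PO4/K2HPO4 buffer pH 7.0, 30 °C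
Reagents that add atoms: none
Why: Biocatalytic conjugate reduction by a flavin-dependent ene-reductase; hydride from the reduced flavin and a proton from the active site add across the activated ring C=C, and the enzyme pocket fixes the face at the methyl-bearing carbon so that the 6R centre should result (neutral pH limits its enolisation).

Step 2
Reactants: 2 (6R)-levodione
Product: 3 (4R,6R)-actinol [(4R,6R)-4-hydroxy-2,2,6-trimethylcyclohexan-1-one, OH and C6 methyl trans]
Conditions: levodione reductase (NADH-dependent ketoreductase), NAD+ (cat.), glucose dehydrogenase, D-glucose, KH2PO4/K2HPO4 buffer pH 7.0, 30 °C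
Reagents that add atoms: none
Why: Enzymatic carbonyl reduction; only the unhindered C4 carbonyl fits the active site (the C1 carbonyl is flanked by a gem-dimethyl and a methyl-bearing carbon), and hydride delivery to one face under enzyme control sets the 4R carbinol, which becomes C3 (R) of the target.

Step 3
Reactants: 3 (4R,6R)-actinol
Product: 4 (4R,6R)-4-[(tert-butyldimethylsilyl)oxy]-2,2,6-trimethylcyclohexan-1-one
Conditions: TBSCl, imidazole, DMF, rt
Reagents that add atoms: tert-butyldimethylsilyl chloride, CC(C)(C)[Si](C)(C)Cl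
Why: Standard imidazole-promoted silylation of a secondary alcohol; the hindered ketone is a spectator and the carbinol configuration is not involved.

Step 4
Reactants: 4 (4R,6R)-4-[(tert-butyldimethylsilyl)oxy]-2,2,6-trimethylcyclohexan-1-one
Product: 6 (4R)-4-[(tert-butyldimethylsilyl)oxy]-2,6,6-trimethylcyclohex-1-en-1-yl trifluoromethanesulfonate, via potassium enolate 5 (not isolated)
Conditions: KN(SiMe3)2, THF, −78 to 0 °C; then PhNTf2, −78 °C to rt
Reagents that add atoms: N-phenylbis(trifluoromethanesulfonimide), O=S(=O)(N(c1ccccc1)S(=O)(=O)C(F)(F)F)C(F)(F)F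
Why: Enolisation and O-triflation of a ketone with a single alpha C–H, so only one enol triflate regioisomer can form; the methyl stereocentre is erased on purpose, while the silyloxy carbon is gamma to the carbonyl and should neither epimerise nor eliminate.

Step 5
Reactants: 7 (2E)-3-methylpent-2-en-4-yn-1-ol
Product: 8 (3E)-5-bromo-3-methylpent-3-en-1-yne
Conditions: PBr3 (0.4 equiv), pyridine (cat.), Et2O, −20 to 0 °C, dark
Reagents that add atoms: phosphorus tribromide, BrP(Br)Br
Why: Bromination of a primary allylic alcohol through its phosphite ester with SN2 displacement at the primary carbon; cold, non-ionising conditions should prevent allylic transposition and keep the E double bond.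

Step 6
Reactants: 8 (3E)-5-bromo-3-methylpent-3-en-1-yne
Product: 9 [(2E)-3-methylpent-2-en-4-yn-1-yl]triphenylphosphonium bromide
Conditions: PPh3, toluene, rt, dark
Reagents that add atoms: triphenylphosphine, c1ccc(cc1)P(c1ccccc1)c1ccccc1
Why: SN2 quaternisation of triphenylphosphine by a primary allylic bromide; the salt should precipitate from toluene with the E geometry and the terminal alkyne intact.

Step 7
Reactants: 9 [(2E)-3-methylpent-2-en-4-yn-1-yl]triphenylphosphonium bromide (2.3 equiv); 10 (2E,4E,6E)-2,7-dimethylocta-2,4,6-trienedial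
Product: 14 all-E C22 heptaene-diyne (3E,5E,7E,9E,11E,13E,15E)-3,7,12,16-tetramethyloctadeca-3,5,7,9,11,13,15-heptaene-1,17-diyne, via phosphorus ylide 11 (not isolated), via C16 enynal 12 (not isolated), via 11-cis isomer 13 (not isolated)
Conditions: NaOMe (2.4 equiv), MeOH/CH2Cl2, −10 °C to rt; aqueous work-up; then heptane, 80 °C, argon, dark; crystallisation
Reagents that add atoms: none
Why: Two-directional Wittig olefination with a semi-stabilised allylic ylide forms C11=C12 and C11'=C12' as E/Z mixtures (methoxide is far too weak to deprotonate the alkyne C–H); the 11-cis forms are strained by the clash of C10–H with the C13 methyl and should relax thermally to trans, under heating mild enough to leave the trisubstituted 9E enyne ends alone, with the least soluble all-E isomer crystallising.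

Step 8
Reactants: 6 (4R)-4-[(tert-butyldimethylsilyl)oxy]-2,6,6-trimethylcyclohex-1-en-1-yl trifluoromethanesulfonate; 14 all-E C22 heptaene-diyne (3 equiv, excess recovered)
Product: 15 C31 octaene-diyne silyl ether: (4R)-4-[(tert-butyldimethylsilyl)oxy]-2,6,6-trimethylcyclohex-1-ene carrying at its ring carbon 1 (C6) the (3E,5E,7E,9E,11E,13E,15E)-3,7,12,16-tetramethyloctadeca-3,5,7,9,11,13,15-heptaene-1,17-diyn-1-yl chain, free C≡C–H at the far end
Conditions: Pd(PPh3)4 (5 mol %), CuI (10 mol %), iPr2NH, THF, rigorously degassed, slow addition of 6, rt to 40 °C, dark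
Reagents that add atoms: none
Why: Sonogashira coupling: zerovalent palladium inserts into the C6–O bond of enol triflate 6, the copper acetylide formed from one C≡C–H terminus of 14 with CuI and iPr2NH transmetalates, and reductive elimination forms the C6–C7 bond. The closest known reaction type is the coupling of 2,6,6-trimethylcyclohexenyl triflates with terminal enynes, run here as a statistical mono-coupling of a symmetric diyne. No ring closes and no stereocentre is created; C3 (R) is a spectator, and the 9E enyne should survive because the catalytic cycle offers no path for double-bond isomerisation at these temperatures. The selectivity needed is mono- over bis-coupling: the two termini are identical and insulated by seven double bonds, so the substrate gives no bias and the outcome is governed by stoichiometry (threefold excess of 14, slow addition of 6), with unreacted 14 recovered. The site of the junction is fixed because 6 is the only enol triflate its ketone can form, and the linear sp carbon of the acetylide tolerates the crowding by the C1 gem-dimethyl and C5 methyl groups. Exclusion of oxygen suppresses oxidative homocoupling of the excess diyne.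

Step 9
Reactants: 15 C31 octaene-diyne silyl ether
Product: 17 (3E,5E,7E,9E,11E,13E,15E)-18-[(4R)-4-[(tert-butyldimethylsilyl)oxy]-2,6,6-trimethylcyclohex-1-en-1-yl]-3,7,12,16-tetramethyloctadeca-3,5,7,9,11,13,15-heptaen-17-yn-2-one, via enol 16 (not isolated)
Conditions: Ph3PAuNTf2 (5 mol %), H2O (10 equiv), 1,4-dioxane, rt, argon, dark
Reagents that add atoms: water, O
Why: Gold-catalysed Markovnikov hydration of a terminal alkyne: the cationic monovalent gold centre activates the unhindered C7'≡C8'–H, water attacks C8', and protodeauration gives the enol that tautomerises to the methyl ketone; the internal C7≡C8 alkyne, shielded by the ring methyls and the C9 methyl, should react far more slowly, the acid-free medium spares the silyl ether and the polyene, and the E geometry at C9'=C10' keeps the alkyne away from C11'=C12' so no dienyne cyclisation is possible.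

Step 10
Reactants: 17 silyl-protected methyl ketone
Product: 18 (3E,5E,7E,9E,11E,13E,15E)-18-[(4R)-4-hydroxy-2,6,6-trimethylcyclohex-1-en-1-yl]-3,7,12,16-tetramethyloctadeca-3,5,7,9,11,13,15-heptaen-17-yn-2-one (CNP0167252.1)
Conditions: HF·pyridine, excess pyridine, THF, 0 °C to rt, dark
Reagents that add atoms: none
Why: Fluoride-driven cleavage of the Si–O bond; the pyridine-buffered reagent is neither basic enough to trigger aldol chemistry of the methyl ketone nor acidic enough to isomerise the polyene, and the C3 carbinol is released with its configuration unchanged.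

**Compound list**

1 | 4-oxoisophorone (2,6,6-trimethylcyclohex-2-ene-1,4-dione) | O=C1C(C)=CC(=O)CC1(C)C | starting material
2 | (6R)-levodione, (6R)-2,2,6-trimethylcyclohexane-1,4-dione | O=C1CC(C)(C)C(=O)[C@H](C)C1 | intermediate
3 | (4R,6R)-actinol, (4R,6R)-4-hydroxy-2,2,6-trimethylcyclohexan-1-one | O=C1[C@H](C)C[C@@H](O)CC1(C)C | intermediate
4 | (4R,6R)-4-[(tert-butyldimethylsilyl)oxy]-2,2,6-trimethylcyclohexan-1-one | O=C1[C@H](C)C[C@@H](O[Si](C)(C)C(C)(C)C)CC1(C)C | intermediate
5 | potassium (4R)-4-[(tert-butyldimethylsilyl)oxy]-2,6,6-trimethylcyclohex-1-en-1-olate (not isolated) | [K+].[O-]C1=C(C)C[C@@H](O[Si](C)(C)C(C)(C)C)CC1(C)C | intermediate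
6 | (4R)-4-[(tert-butyldimethylsilyl)oxy]-2,6,6-trimethylcyclohex-1-en-1-yl trifluoromethanesulfonate | FC(F)(F)S(=O)(=O)OC1=C(C)C[C@@H](O[Si](C)(C)C(C)(C)C)CC1(C)C | intermediate
7 | (2E)-3-methylpent-2-en-4-yn-1-ol | C#C/C(C)=C/CO | starting material
8 | (3E)-5-bromo-3-methylpent-3-en-1-yne | C#C/C(C)=C/CBr | intermediate
9 | [(2E)-3-methylpent-2-en-4-yn-1-yl]triphenylphosphonium bromide | C#C/C(C)=C/C[P+](c1ccccc1)(c1ccccc1)c1ccccc1.[Br-] | intermediate
10 | (2E,4E,6E)-2,7-dimethylocta-2,4,6-trienedial (C10 dialdehyde) | O=C/C(C)=C/C=C/C=C(C)/C=O | starting material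
11 | [(2E)-3-methylpent-2-en-4-yn-1-ylidene]triphenylphosphorane (ylide, not isolated) | C#C/C(C)=C/C=P(c1ccccc1)(c1ccccc1)c1ccccc1 | intermediate
12 | (2E,4E,6E,8E,10E)-2,7,11-trimethyltrideca-2,4,6,8,10-pentaen-12-ynal (C16 enynal, not isolated; its C8=C9 bond forms as an E/Z mixture, E form drawn) | C#C/C(C)=C/C=C/C(C)=C/C=C/C=C(C)/C=O | intermediate
13 | (3E,5Z,7E,9E,11E,13E,15E)-3,7,12,16-tetramethyloctadeca-3,5,7,9,11,13,15-heptaene-1,17-diyne (11-cis isomer of 14, representative of the cis forms, not isolated) | C#C/C(C)=C/C=C\C(C)=C\C=C\C=C(C)\C=C\C=C(/C)C#C | intermediate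
14 | (3E,5E,7E,9E,11E,13E,15E)-3,7,12,16-tetramethyloctadeca-3,5,7,9,11,13,15-heptaene-1,17-diyne (all-E C22 heptaene-diyne) | C#C/C(C)=C/C=C/C(C)=C/C=C/C=C(C)/C=C/C=C(\C)C#C | intermediate
15 | (4R)-4-[(tert-butyldimethylsilyl)oxy]-2,6,6-trimethyl-1-[(3E,5E,7E,9E,11E,13E,15E)-3,7,12,16-tetramethyloctadeca-3,5,7,9,11,13,15-heptaene-1,17-diyn-1-yl]cyclohex-1-ene (C31 octaene-diyne) | C#C/C(C)=C/C=C/C(C)=C/C=C/C=C(C)/C=C/C=C(\C)C#CC1=C(C)C[C@@H](O[Si](C)(C)C(C)(C)C)CC1(C)C | intermediate
16 | (3E,5E,7E,9E,11E,13E,15E)-18-[(4R)-4-[(tert-butyldimethylsilyl)oxy]-2,6,6-trimethylcyclohex-1-en-1-yl]-3,7,12,16-tetramethyloctadeca-1,3,5,7,9,11,13,15-octaen-17-yn-2-ol (enol, not isolated) | C=C(O)/C(C)=C/C=C/C(C)=C/C=C/C=C(C)/C=C/C=C(\C)C#CC1=C(C)C[C@@H](O[Si](C)(C)C(C)(C)C)CC1(C)C | intermediate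
17 | (3E,5E,7E,9E,11E,13E,15E)-18-[(4R)-4-[(tert-butyldimethylsilyl)oxy]-2,6,6-trimethylcyclohex-1-en-1-yl]-3,7,12,16-tetramethyloctadeca-3,5,7,9,11,13,15-heptaen-17-yn-2-one | CC(=O)/C(C)=C/C=C/C(C)=C/C=C/C=C(C)/C=C/C=C(\C)C#CC1=C(C)C[C@@H](O[Si](C)(C)C(C)(C)C)CC1(C)C | intermediate
18 | (3E,5E,7E,9E,11E,13E,15E)-18-[(4R)-4-hydroxy-2,6,6-trimethylcyclohex-1-en-1-yl]-3,7,12,16-tetramethyloctadeca-3,5,7,9,11,13,15-heptaen-17-yn-2-one (CNP0167252.1) | CC(=O)/C(C)=C/C=C/C(C)=C/C=C/C=C(C)/C=C/C=C(\C)C#CC1=C(C)C[C@@H](O)CC1(C)C | target

**Step count**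

Total steps: 10. Longest linear sequence: 7 steps (steps 1, 2, 3, 4, 8, 9, 10); the chain branch (steps 5, 6, 7) joins at step 8.

**Steps most likely to fail, with fallbacks**

1. Step 9 (gold-catalysed hydration). The cationic gold centre may engage the electron-rich polyene or the internal alkyne instead of the terminal one, causing E/Z scrambling, over-hydration or slow decomposition before the terminal alkyne is consumed. The fallback avoids alkyne hydration altogether and builds the methyl ketone by olefination; it sets out from 9 and 10 and comes back at 17. The ylide from 9 (1 equiv, NaOMe) is added slowly to an excess of 10, so that after thermal relaxation the C16 enynal 12 is isolated and surplus 10 recovered. Horner–Wadsworth–Emmons reaction of 12 with diethyl (cyanomethyl)phosphonate (NaH, THF) should give (2E,4E,6E,8E,10E,12E)-4,9,13-trimethylpentadeca-2,4,6,8,10,12-hexaen-14-ynenitrile F1. Reduction with iBu2AlH (toluene, −78 °C, then cold dilute HCl) gives (2E,4E,6E,8E,10E,12E)-4,9,13-trimethylpentadeca-2,4,6,8,10,12-hexaen-14-ynal F2. A second Horner–Wadsworth–Emmons reaction with diethyl (3-oxobutan-2-yl)phosphonate (NaH, THF) installs the C9'=C10' bond and the acetyl group, giving (3E,5E,7E,9E,11E,13E,15E)-3,7,12,16-tetramethyloctadeca-3,5,7,9,11,13,15-heptaen-17-yn-2-one F3. Its single terminal alkyne is then coupled with triflate 6 under the conditions of step 8, without any excess, to give 17.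

2. Step 8 (mono-Sonogashira coupling). Over-coupling at the second terminus, oxidative homocoupling of the excess diyne, or poor solubility of the symmetric polyene may erode the yield based on the chiral triflate. The fallback forms the same C6–C7 bond on a small alkyne that has only one terminus; it sets out from 6 and 7 and comes back at 15. Sonogashira coupling of 6 with enynol 7 (Pd(PPh3)4, CuI, iPr2NH) should give (2E)-5-[(4R)-4-[(tert-butyldimethylsilyl)oxy]-2,6,6-trimethylcyclohex-1-en-1-yl]-3-methylpent-2-en-4-yn-1-ol F4. Appel bromination (CBr4, PPh3, CH2Cl2, −20 °C) gives the allylic bromide (4R)-1-[(3E)-5-bromo-3-methylpent-3-en-1-yn-1-yl]-4-[(tert-butyldimethylsilyl)oxy]-2,6,6-trimethylcyclohex-1-ene F5, and PPh3 in toluene converts it into the C15 salt [(2E)-5-[(4R)-4-[(tert-butyldimethylsilyl)oxy]-2,6,6-trimethylcyclohex-1-en-1-yl]-3-methylpent-2-en-4-yn-1-yl]triphenylphosphonium bromide F6. Wittig reaction of F6 (NaOMe) with the C16 enynal 12, isolated from a mono-olefination of excess 10 with 9 as above, followed by thermal relaxation of the new C11=C12 bond, gives 15.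

3. Step 7 (double Wittig reaction and thermal relaxation). The cis-to-trans relaxation at C11 and C11' may be incomplete, or the heating may begin to erode the 9E enyne ends, leaving an isomer mixture that does not crystallise cleanly. The fallback replaces the Wittig reaction by an E-selective phosphonate olefination that needs no heating; it sets out from 8 and comes back at 14. Arbuzov reaction of bromide 8 with P(OEt)3 (neat, 90 °C) gives diethyl [(2E)-3-methylpent-2-en-4-yn-1-yl]phosphonate F7. Its anion (2.2 equiv, NaN(SiMe3)2, THF, −78 to 0 °C) should undergo a double Horner–Wadsworth–Emmons reaction with dialdehyde 10 to give 14 with both new double bonds trans.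

Further compounds
F1 | step 9 | (2E,4E,6E,8E,10E,12E)-4,9,13-trimethylpentadeca-2,4,6,8,10,12-hexaen-14-ynenitrile | C#C/C(C)=C/C=C/C(C)=C/C=C/C=C(C)/C=C/C#N
F2 | step 9 | (2E,4E,6E,8E,10E,12E)-4,9,13-trimethylpentadeca-2,4,6,8,10,12-hexaen-14-ynal | C#C/C(C)=C/C=C/C(C)=C/C=C/C=C(C)/C=C/C=O
F3 | step 9 | (3E,5E,7E,9E,11E,13E,15E)-3,7,12,16-tetramethyloctadeca-3,5,7,9,11,13,15-heptaen-17-yn-2-one | CC(=O)/C(C)=C/C=C/C(C)=C/C=C/C=C(C)/C=C/C=C(\C)C#C
F4 | step 8 | (2E)-5-[(4R)-4-[(tert-butyldimethylsilyl)oxy]-2,6,6-trimethylcyclohex-1-en-1-yl]-3-methylpent-2-en-4-yn-1-ol | OC/C=C(\C)C#CC1=C(C)C[C@@H](O[Si](C)(C)C(C)(C)C)CC1(C)C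
F5 | step 8 | (4R)-1-[(3E)-5-bromo-3-methylpent-3-en-1-yn-1-yl]-4-[(tert-butyldimethylsilyl)oxy]-2,6,6-trimethylcyclohex-1-ene | BrC/C=C(\C)C#CC1=C(C)C[C@@H](O[Si](C)(C)C(C)(C)C)CC1(C)C
F6 | step 8 | [(2E)-5-[(4R)-4-[(tert-butyldimethylsilyl)oxy]-2,6,6-trimethylcyclohex-1-en-1-yl]-3-methylpent-2-en-4-yn-1-yl]triphenylphosphonium bromide | [Br-].c1ccccc1[P+](c1ccccc1)(c1ccccc1)C/C=C(\C)C#CC1=C(C)C[C@@H](O[Si](C)(C)C(C)(C)C)CC1(C)C
F7 | step 7 | diethyl [(2E)-3-methylpent-2-en-4-yn-1-yl]phosphonate | C#C/C(C)=C/CP(=O)(OCC)OCC
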